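Counted in molar, the L loaded at 5 mol% on 2 M of G is 0.100 M in each flask of the table below, and each charge of J is held against that figure.

| flask | G | J | L | remark | time |
|---|---|---|---|---|---|
| zeta | 2 M | 0.027 M | 5 mol% | run made earlier |  |
| epsilon | 2 M | 0.23 M | 5 mol% | run made earlier |  |
| noon | 2.0 M | 0.0600 M | 5 mol% |  | 2.5 d |
| spring | 2.0 M | 0.180 M | 5 mol% |  | 2.5 d |
| midnight | 2.0 M | 0.0200 M | 5 mol% |  | 2.5 d |

- zeta (time / h: G / %, Z / %): 8.00: 33, 66; 15.0: 10, 90; 20.0: 4, 93; 30.0: 0, 101; 40.0: 0, 101
- epsilon (time / h: G / %, Z / %): 3.00: 78, 21; 6.00: 73, 23; 10.0: 70, 25; 15.0: 70, 29; 25.0: 71, 29; 40.0: 71, 24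

(scatter of a reading: 2 percentage points)

1. which of these there is most of at the end, counted by the G in it, noon (Z / G)
2. which of these there is most of at the end, counted by the G in it, spring (Z / G)
3. which of these there is most of at the end, counted by the G in it, midnight (Z / G)
4. the largest of these amounts at the end, in percent of the G charged, noon
5. the largest of these amounts at the end, in percent of the G charged, spring
6. the largest of these amounts at the end, in percent of the G charged, midnight

The zeta run, with 0.027 M of J, less than that figure, carries G down to 0%. The epsilon run, with 0.23 M of J, more than that figure, stands at 71% of G after 40.0 h. This suggests a working guess: each J removes one unit of catalyst, so what goes on working is the surplus s, the charge of L less the charge of J. In the zeta run s is 0.0730 M. Between 8.00 h and 15.0 h G falls there with a pseudo-first-order constant k of 0.171 /h, a reading that carries the scatter. Dividing gives κ = 2.34 /M/h, the rate constant per molar of surplus.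

Now the question turned round. With t the time of 2.5 d, this reckoning lets G keep more than half of its charge if κst stays under the logarithm of two, that is, if s lies below s* = 0.00494 M. Noon has s = 0.0400 M and midnight s = 0.0800 M, both above s*, so both should end with Z: G near 0.364% at noon and 0.00135% at midnight. Spring has s = −0.0800 M, no surplus, so it should stop as epsilon did, with G the larger, somewhat under epsilon's level because it carries less J.

The forecast gives Z at 97% for noon, G at 59% for spring and Z at 100% for midnight, saying of spring: “catalyst dies”.

The flasks give Z at 99.3% for noon, G at 62.7% for spring and Z at >99.9% for midnight.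

    G + L → D + Z (k = 0.380 /M/h)
    G + D → Z + D, rate k2*[D]*[G] (k = 2.00 /M/h)
    D + J → X (k = 3.80 /M/h)
    L → E (k = 0.0150 /h)

In midnight, L is used by the path to D 51 times as fast as by the path to E at the start, and 24 times as fast at 0.222 d, and at 2.50 d D stands at 0.0772 M against s of 0.0800 M. At 1.25 d κs reckons midnight's G at 0.364%, and the flask holds 1.04%. The neighbour, midnight with 1.2 mol% of L, has s = 0.00400 M, below s*, so κ reckons its G at 57.0%, but that flask ends with G at 31.2% and Z at 68.8%, with D at 0.00575 M, more than its s.

(The earlier runs and the new flask stem from a simulated flask for substances that don't exist, noise included.)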